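The beta run ends with 16 % target at 30.0 min, after 30 % at 2.50 min, and I reckon from that leftover.

| flask | substrate | first nucleophile | second nucleophile | remark | time |
|---|---|---|---|---|---|
| theta | 1 mM | 1 equiv | 1.5 equiv | run made earlier |  |
| beta | 1.5 mM | 1 equiv | 1.5 equiv | run made earlier |  |
| zeta | 2 mM | 1 equiv | 0.75 equiv | run made earlier |  |
| flask | 2.0 mM | 1.00 equiv | 1.50 equiv |  | 25 min |

| run | time / min | other capture product / % | target / % |
|---|---|---|---|
| theta | 6.00 | 32 | 22 |
| theta | 12.0 | 29 | 16 |
| theta | 20.0 | 32 | 15 |
| theta | 25.0 | 34 | 17 |
| theta | 30.0 | 33 | 18 |
| beta | 2.50 | 34 | 30 |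
| beta | 8.00 | 33 | 15 |
| beta | 15.0 | 31 | 18 |
| beta | 20.0 | 37 | 17 |
| beta | 30.0 | 34 | 16 |
| zeta | 2.50 | 24 | 39 |
| zeta | 8.00 | 23 | 21 |
| zeta | 15.0 | 25 | 24 |
| zeta | 20.0 | 25 | 21 |
| zeta | 30.0 | 24 | 19 |

(each reading ± 2 percentage points)

- share of other capture product in other capture product plus target at 0.80 s
- share of other capture product in other capture product plus target at 25 min
- which of other capture product and target there is more of at 25 min

- the numbers in the tables scatter with a standard deviation of 2 percentage points

The shortest rung I can read is capture: in the beta run other capture product already stands at 34 % at 2.50 min, against 34 % at 30.0 min. Next comes the fall of target, which reaches 15 % by 8.00 min in that run. Then comes a plateau, and the flask's 25 min lies on it, 3.12 times that span. The early time 0.80 s comes well before the first reading, so for that share I have a ceiling and no value: the first beta reading gives 53.1 %, the beta share then climbs to 68.8 % at 8.00 min, and I expect the flask's share at the early time to lie below that first reading, though this is a statement about the proportion of target and not its amount.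

Theta and beta differ in c(substrate) yet show similar plateaus, while theta and zeta share a c(second nucleophile) of 1.50 mM and differ. So I reckon in equivalents. The late theta and beta readings give 1.33 for the plateau odds of other capture product over target, divided by the equivalents of second over first nucleophile, a selectivity factor of the plateau. Zeta reads 1.54, with its scatter. For the flask this makes odds of 1.99, above one, so I expect more other capture product than target, at a share of 66.6 %.

The forecast says 36 % (30 % to 43 %) early and 67 % (63 % to 71 %) late, with other capture product ahead, since “The outcome therefore follows equivalents rather than concentration”.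

The flask gives 32.9 % at 0.80 s and 70.4 % at 25 min, with 36.2 % other capture product against 15.2 % target, so its own factor is 1.59.

    substrate → intermediate (k = 0.0190 s⁻¹)
    first nucleophile + intermediate → target (k = 3540 M⁻¹ s⁻¹)
    second nucleophile + intermediate → other capture product (k = 1150 M⁻¹ s⁻¹)
    intermediate → solvolysis product (k = 0.386 s⁻¹)
    intermediate → side product (k = 0.149 s⁻¹)
    target ⇌ isomer of the product (K = 2.76, k = 0.00595 s⁻¹)

The flask's plateau is target standing beside 42.1 % isomer of the product, with a relaxation half-life of 1.43 min, short against 25 min. The neighbouring flask changes the first nucleophile to 4.00 equiv. Its equivalents ratio is 0.375, so 1.33 gives odds of 0.498 and a share of 33.2 %. That neighbouring flask ends at 33.2 %, with target ahead, 23.1 % against 11.4 % other capture product.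

(The data were computed for an exercise; the scatter is artificial.)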